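**Retrosynthetic overview** (chroman numbering for rings B and C: O1, C2, C3, C4, C4a, C5–C8, C8a)

1. Ring C is opened at O1–C2 and ring B is taken back to a non-aromatic isomer, the α-ketol dienone 17. One acid treatment should aromatize ring B by double-bond migration and then close ring C. Ring A is bought, the ring B carbocycle is bought as cyclohexane-1,3-dione and aromatized late, and ring C is formed last.
2. Enabling feature: in 17 the C8a oxygen is a ketone flanked by the C4a prenyl group and the C8 carbinol, and the exocyclic C6=C1' alkylidene stores the missing unsaturation. Ring B is therefore a masked catechol whose C8a hydroxyl, once unveiled, sits next to a prenyl group whose tertiary carbon becomes C2.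
3. 17 comes from vinylogous ester 11 by Stork–Danheiser chemistry, which sets the three contiguous carbon substituents without aromatic substitution. The dione C2 prenyl becomes the C4a arm, α'-aldol condensation with aldehyde 8 gives the C6 chain, allyl addition with carbonyl transposition gives C5, and α'-hydroxylation gives O8.
4. Aldehyde 8 (ring A) comes from 2,4-dihydroxybenzaldehyde by O-prenylation, aromatic Claisen rearrangement (1,1-dimethylallyl group), Wittig homologation and conjugate reduction.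
5. After the key step the C5 allyl group is converted to prenyl by cross-metathesis and the two silyl ethers are removed.

Key step: step 12

Remark: Ar = 5-(2-methylbut-3-en-2-yl)-2,4-bis[(triisopropylsilyl)oxy]phenyl. Kazinol D is achiral; the stereocentres of 4, 12, 13, 15 and 17 are formed without control and are erased by tautomerization, elimination, hydrolysis or aromatization.

**Step 1**
Reactants: 1 2,4-dihydroxybenzaldehyde
Product: 2 2-hydroxy-4-[(3-methylbut-2-en-1-yl)oxy]benzaldehyde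
Conditions: prenyl bromide, K2CO3, acetone, 40 °C
Reagents that add atoms: prenyl bromide (1-bromo-3-methylbut-2-ene), CC(C)=CCBr
Why: Williamson etherification; the C2 hydroxyl is hydrogen-bonded to the formyl group, so the C4 phenoxide should be alkylated selectively.

**Step 2**
Reactants: 2 2-hydroxy-4-[(3-methylbut-2-en-1-yl)oxy]benzaldehyde
Product: 3 4-[(3-methylbut-2-en-1-yl)oxy]-2-[(triisopropylsilyl)oxy]benzaldehyde
Conditions: TIPSCl, imidazole, DMF, rt
Reagents that add atoms: triisopropylsilyl chloride, CC(C)[Si](Cl)(C(C)C)C(C)C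
Why: Silylation of the remaining phenol removes the OH···O=C chelation that would steer the coming rearrangement to C3 and installs a fluoride-labile group.

**Step 3**
Reactants: 3 4-[(3-methylbut-2-en-1-yl)oxy]-2-[(triisopropylsilyl)oxy]benzaldehyde
Product: 5 4-hydroxy-5-(2-methylbut-3-en-2-yl)-2-[(triisopropylsilyl)oxy]benzaldehyde, via ortho-dienone 4 (not isolated)
Conditions: PhNEt2, 190 °C, sealed tube
Reagents that add atoms: none
Why: Aromatic Claisen rearrangement, a [3,3] shift that transfers the allyl unit with inversion to give the 1,1-dimethylallyl group; it should go to C5 and not to C3 because C3 is flanked by the bulky silyloxy group, and tautomerization of the dienone restores the phenol.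

**Step 4**
Reactants: 5 4-hydroxy-5-(2-methylbut-3-en-2-yl)-2-[(triisopropylsilyl)oxy]benzaldehyde
Product: 6 5-(2-methylbut-3-en-2-yl)-2,4-bis[(triisopropylsilyl)oxy]benzaldehyde
Conditions: TIPSOTf, 2,6-lutidine, CH2Cl2, 0 °C to rt
Reagents that add atoms: triisopropylsilyl trifluoromethanesulfonate, CC(C)[Si](OS(=O)(=O)C(F)(F)F)(C(C)C)C(C)C
Why: The silyl triflate should silylate the hindered phenol next to the quaternary carbon, which later prevents acid-induced cyclization of the 1,1-dimethylallyl group onto this oxygen.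

**Step 5**
Reactants: 6 5-(2-methylbut-3-en-2-yl)-2,4-bis[(triisopropylsilyl)oxy]benzaldehyde
Product: 7 (2E)-3-Ar-prop-2-enal
Conditions: Ph3P=CHCHO, toluene, 80 °C
Reagents that add atoms: (triphenylphosphoranylidene)acetaldehyde, O=CC=P(c1ccccc1)(c1ccccc1)c1ccccc1
Why: Wittig olefination with a stabilized formyl ylide should give the E-enal and adds the two missing chain carbons.

**Step 6**
Reactants: 7 (2E)-3-Ar-prop-2-enal
Product: 8 3-Ar-propanal
Conditions: Hantzsch ester, dibenzylammonium trifluoroacetate (cat.), THF, rt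
Reagents that add atoms: none
Why: Iminium-catalysed conjugate transfer hydrogenation reduces only the polarized C=C of the enal, so the isolated vinyl group, the aldehyde and the aryl silyl ethers should remain.

**Step 7**
Reactants: 9 cyclohexane-1,3-dione
Product: 10 2-(3-methylbut-2-en-1-yl)cyclohexane-1,3-dione
Conditions: prenyl bromide, KOH, H2O, rt
Reagents that add atoms: prenyl bromide (1-bromo-3-methylbut-2-ene), CC(C)=CCBr
Why: C-alkylation of the dione enolate, favoured over O-alkylation in water, at the primary carbon of the allylic bromide.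

**Step 8**
Reactants: 10 2-(3-methylbut-2-en-1-yl)cyclohexane-1,3-dione
Product: 11 3-methoxy-2-(3-methylbut-2-en-1-yl)cyclohex-2-en-1-one
Conditions: Me2SO4, K2CO3, acetone, reflux
Reagents that add atoms: dimethyl sulfate, COS(=O)(=O)OC
Why: O-methylation of a 2-substituted 1,3-dione with a hard electrophile gives the vinylogous ester, and the base-only conditions avoid acid cyclization of the 2-prenyl dione to a fused dihydropyran.

**Step 9**
Reactants: 11 3-methoxy-2-(3-methylbut-2-en-1-yl)cyclohex-2-en-1-one; 8 3-Ar-propanal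
Product: 14 (6E)-6-(3-Ar-propylidene)-3-methoxy-2-(3-methylbut-2-en-1-yl)cyclohex-2-en-1-one, via aldol adduct 12 (not isolated), via mesylate 13 (not isolated)
Conditions: LiN(i-Pr)2, THF, −78 °C; 8; MsCl, −78 to 0 °C; DBU, rt
Reagents that add atoms: none
Why: Stork–Danheiser kinetic α'-enolate of the vinylogous ester adds to the aldehyde, and mesylation with E1cB elimination completes the aldol condensation, giving the E-alkylidene with the chain anti to the carbonyl.

**Step 10**
Reactants: 14 (6E)-6-(3-Ar-propylidene)-3-methoxy-2-(3-methylbut-2-en-1-yl)cyclohex-2-en-1-one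
Product: 16 (4E)-4-(3-Ar-propylidene)-2-(3-methylbut-2-en-1-yl)-3-(prop-2-en-1-yl)cyclohex-2-en-1-one, via tertiary carbinol 15 (not isolated)
Conditions: CH2=CHCH2MgBr, THF, −78 to 0 °C; then 1 M HCl, THF, 0 °C
Reagents that add atoms: allylmagnesium bromide, C=CC[Mg]Br; water, O
Why: Stork–Danheiser 1,2-addition of the allyl Grignard reagent to the vinylogous ester carbonyl, then acid ionization of the carbinol, water capture at the methoxy-bearing carbon and loss of methanol transpose the carbonyl while the exocyclic alkene is kept.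

**Step 11**
Reactants: 16 (4E)-4-(3-Ar-propylidene)-2-(3-methylbut-2-en-1-yl)-3-(prop-2-en-1-yl)cyclohex-2-en-1-one
Product: 17 (4E)-6-hydroxy-4-(3-Ar-propylidene)-2-(3-methylbut-2-en-1-yl)-3-(prop-2-en-1-yl)cyclohex-2-en-1-one (racemic)
Conditions: KN(SiMe3)2, THF, −78 °C; 3-phenyl-2-(phenylsulfonyl)oxaziridine; AcOH quench
Reagents that add atoms: 3-phenyl-2-(phenylsulfonyl)oxaziridine, O=S(=O)(c1ccccc1)N1OC1c1ccccc1
Why: Kinetic deprotonation at the α' methylene with a hindered amide base and enolate oxidation by the N-sulfonyloxaziridine (Davis hydroxylation) should install the future O8; the new stereocentre is racemic and is erased in step 12.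

**Step 12**
Reactants: 17 (4E)-6-hydroxy-4-(3-Ar-propylidene)-2-(3-methylbut-2-en-1-yl)-3-(prop-2-en-1-yl)cyclohex-2-en-1-one
Product: 19 6-(3-Ar-propyl)-2,2-dimethyl-5-(prop-2-en-1-yl)-3,4-dihydro-2H-chromen-8-ol, via catechol 18 (not isolated)
Conditions: TsOH·H2O (20 mol %), toluene, 80 °C
Reagents that add atoms: none
Why: Acid-catalysed enolization of the α-ketol gives an ene-diol with two endocyclic double bonds and the exocyclic C6=C1' bond; protonation at C1' and loss of H-7 should aromatize ring B to catechol 18, the known isoaromatization of alkylidenecyclohexenones to phenols. The same acid then protonates the trisubstituted alkene of the C4a prenyl group in the Markovnikov sense, and the C8a hydroxyl captures the tertiary cation at C2, the known cycloetherification of ortho-prenylphenols to 2,2-dimethylchromans. Ring C closes in a cationic 6-endo-trig mode, ring B is aromatized and not closed, and no stereocentre is formed. The closure must use O8a and not O8, which is secured because only O8a has an ortho prenyl group. Only the prenyl group gives a tertiary cation, so the C5 allyl group and the hindered vinyl group on ring A should stay untouched, and the silyl ethers on ring A block cyclization of its 1,1-dimethylallyl group. The C8 oxygen should not be lost because it sits α to the carbonyl, where ionization is disfavoured, and becomes vinylic at the first enolization.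

**Step 13**
Reactants: 19 6-(3-Ar-propyl)-2,2-dimethyl-5-(prop-2-en-1-yl)-3,4-dihydro-2H-chromen-8-ol
Product: 20 6-(3-Ar-propyl)-2,2-dimethyl-5-(3-methylbut-2-en-1-yl)-3,4-dihydro-2H-chromen-8-ol
Conditions: 2-methylbut-2-ene (excess), second-generation Hoveyda–Grubbs catalyst (5 mol %), CH2Cl2, 40 °C
Reagents that add atoms: 2-methylbut-2-ene, CC=C(C)C
Why: Olefin cross-metathesis of the unhindered terminal allyl group with excess 2-methylbut-2-ene should give the prenyl group, while the vinyl group on the quaternary carbon of ring A is too hindered to react.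

**Step 14**
Reactants: 20 6-(3-Ar-propyl)-2,2-dimethyl-5-(3-methylbut-2-en-1-yl)-3,4-dihydro-2H-chromen-8-ol
Product: 21 Kazinol D
Conditions: Bu4NF, AcOH, THF, 0 °C
Reagents that add atoms: none
Why: Fluoride cleaves both aryl silyl ethers, and the acetic acid buffer keeps the electron-rich phenols and the 1,1-dimethylallyl phenol away from strong base or acid.

**Compound list**

1 | 2,4-dihydroxybenzaldehyde | O=Cc1ccc(O)cc1O | starting material
2 | 2-hydroxy-4-[(3-methylbut-2-en-1-yl)oxy]benzaldehyde | O=Cc1ccc(OCC=C(C)C)cc1O | intermediate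
3 | 4-[(3-methylbut-2-en-1-yl)oxy]-2-[(triisopropylsilyl)oxy]benzaldehyde | O=Cc1ccc(OCC=C(C)C)cc1O[Si](C(C)C)(C(C)C)C(C)C | intermediate
4 | 3-(2-methylbut-3-en-2-yl)-4-oxo-6-[(triisopropylsilyl)oxy]cyclohexa-1,5-diene-1-carbaldehyde (racemic, not isolated) | O=CC1=CC(C(C)(C)C=C)C(=O)C=C1O[Si](C(C)C)(C(C)C)C(C)C | intermediate
5 | 4-hydroxy-5-(2-methylbut-3-en-2-yl)-2-[(triisopropylsilyl)oxy]benzaldehyde | O=Cc1cc(C(C)(C)C=C)c(O)cc1O[Si](C(C)C)(C(C)C)C(C)C | intermediate
6 | 5-(2-methylbut-3-en-2-yl)-2,4-bis[(triisopropylsilyl)oxy]benzaldehyde | O=Cc1cc(C(C)(C)C=C)c(O[Si](C(C)C)(C(C)C)C(C)C)cc1O[Si](C(C)C)(C(C)C)C(C)C | intermediate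
7 | (2E)-3-Ar-prop-2-enal | O=C/C=C/c1cc(C(C)(C)C=C)c(O[Si](C(C)C)(C(C)C)C(C)C)cc1O[Si](C(C)C)(C(C)C)C(C)C | intermediate
8 | 3-Ar-propanal | O=CCCc1cc(C(C)(C)C=C)c(O[Si](C(C)C)(C(C)C)C(C)C)cc1O[Si](C(C)C)(C(C)C)C(C)C | intermediate
9 | cyclohexane-1,3-dione | O=C1CCCC(=O)C1 | starting material
10 | 2-(3-methylbut-2-en-1-yl)cyclohexane-1,3-dione | CC(C)=CCC1C(=O)CCCC1=O | intermediate
11 | 3-methoxy-2-(3-methylbut-2-en-1-yl)cyclohex-2-en-1-one | COC1=C(CC=C(C)C)C(=O)CCC1 | intermediate
12 | 6-(3-Ar-1-hydroxypropyl)-3-methoxy-2-(3-methylbut-2-en-1-yl)cyclohex-2-en-1-one (diastereomer mixture, not isolated) | COC1=C(CC=C(C)C)C(=O)C(C(O)CCc2cc(C(C)(C)C=C)c(O[Si](C(C)C)(C(C)C)C(C)C)cc2O[Si](C(C)C)(C(C)C)C(C)C)CC1 | intermediate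
13 | methanesulfonate of 12 (diastereomer mixture, not isolated) | COC1=C(CC=C(C)C)C(=O)C(C(OS(C)(=O)=O)CCc2cc(C(C)(C)C=C)c(O[Si](C(C)C)(C(C)C)C(C)C)cc2O[Si](C(C)C)(C(C)C)C(C)C)CC1 | intermediate
14 | (6E)-6-(3-Ar-propylidene)-3-methoxy-2-(3-methylbut-2-en-1-yl)cyclohex-2-en-1-one | COC1=C(CC=C(C)C)C(=O)/C(=C/CCc2cc(C(C)(C)C=C)c(O[Si](C(C)C)(C(C)C)C(C)C)cc2O[Si](C(C)C)(C(C)C)C(C)C)CC1 | intermediate
15 | (6E)-6-(3-Ar-propylidene)-3-methoxy-2-(3-methylbut-2-en-1-yl)-1-(prop-2-en-1-yl)cyclohex-2-en-1-ol (racemic, not isolated) | COC1=C(CC=C(C)C)C(O)(CC=C)/C(=C/CCc2cc(C(C)(C)C=C)c(O[Si](C(C)C)(C(C)C)C(C)C)cc2O[Si](C(C)C)(C(C)C)C(C)C)CC1 | intermediate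
16 | (4E)-4-(3-Ar-propylidene)-2-(3-methylbut-2-en-1-yl)-3-(prop-2-en-1-yl)cyclohex-2-en-1-one | O=C1CC/C(=C\CCc2cc(C(C)(C)C=C)c(O[Si](C(C)C)(C(C)C)C(C)C)cc2O[Si](C(C)C)(C(C)C)C(C)C)C(CC=C)=C1CC=C(C)C | intermediate
17 | (4E)-6-hydroxy-4-(3-Ar-propylidene)-2-(3-methylbut-2-en-1-yl)-3-(prop-2-en-1-yl)cyclohex-2-en-1-one (racemic) | O=C1C(O)C/C(=C\CCc2cc(C(C)(C)C=C)c(O[Si](C(C)C)(C(C)C)C(C)C)cc2O[Si](C(C)C)(C(C)C)C(C)C)C(CC=C)=C1CC=C(C)C | intermediate
18 | 5-(3-Ar-propyl)-3-(3-methylbut-2-en-1-yl)-4-(prop-2-en-1-yl)benzene-1,2-diol (not isolated) | Oc1c(O)cc(CCCc2cc(C(C)(C)C=C)c(O[Si](C(C)C)(C(C)C)C(C)C)cc2O[Si](C(C)C)(C(C)C)C(C)C)c(CC=C)c1CC=C(C)C | intermediate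
19 | 6-(3-Ar-propyl)-2,2-dimethyl-5-(prop-2-en-1-yl)-3,4-dihydro-2H-chromen-8-ol | CC1(C)CCc2c(CC=C)c(CCCc3cc(C(C)(C)C=C)c(O[Si](C(C)C)(C(C)C)C(C)C)cc3O[Si](C(C)C)(C(C)C)C(C)C)cc(O)c2O1 | intermediate
20 | 6-(3-Ar-propyl)-2,2-dimethyl-5-(3-methylbut-2-en-1-yl)-3,4-dihydro-2H-chromen-8-ol (bis-silyl ether of Kazinol D) | CC1(C)CCc2c(CC=C(C)C)c(CCCc3cc(C(C)(C)C=C)c(O[Si](C(C)C)(C(C)C)C(C)C)cc3O[Si](C(C)C)(C(C)C)C(C)C)cc(O)c2O1 | intermediate
21 | Kazinol D, 4-{3-[8-hydroxy-2,2-dimethyl-5-(3-methylbut-2-en-1-yl)-3,4-dihydro-2H-chromen-6-yl]propyl}-6-(2-methylbut-3-en-2-yl)benzene-1,3-diol | C=CC(C)(C)c1cc(CCCc2cc(O)c3c(c2CC=C(C)C)CCC(C)(C)O3)c(O)cc1O | target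

**Totals**

Total step count: 14. Longest linear sequence: 12 steps (steps 1–6 and 9–14); steps 7 and 8 form the short branch.

**Steps most likely to fail**

Step 12. The acid may divert the isomerization. It could stall at a styrene-type isomer, or dehydrate the α-ketol through a quinone methide manifold with loss of the C8 oxygen, before ring B is aromatic. Fallback: aromatize by oxidation from a saturated side chain, so that O8 is carried as a ketone and cannot be lost. The fallback sets out from 14. Conjugate reduction of the exocyclic enone with [(Ph3P)CuH]6 should give 6-(3-Ar-propyl)-3-methoxy-2-(3-methylbut-2-en-1-yl)cyclohex-2-en-1-one F1. Allylmagnesium bromide followed by 1 M HCl should give, through the carbinol F2, the enone 4-(3-Ar-propyl)-2-(3-methylbut-2-en-1-yl)-3-(prop-2-en-1-yl)cyclohex-2-en-1-one F3. Hydroxylation as in step 11 should give the ketol F4. Swern oxidation ((COCl)2, DMSO, Et3N) should give the cyclohex-3-ene-1,2-dione F5, which tautomerizes under the amine to catechol 18. The fallback comes back at 18, which the conditions of step 12 should close to 19.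

Step 11. Deprotonation may occur at the doubly allylic CH2 of the C3 allyl group, or the base may trigger premature aromatization, either of which gives material without the C8 oxygen. Fallback: place the oxygen after aromatization by phenol-directed chemistry. The fallback sets out from 16. Base-mediated isoaromatization (KOt-Bu, THF) should give 4-(3-Ar-propyl)-2-(3-methylbut-2-en-1-yl)-3-(prop-2-en-1-yl)phenol F6. Ortho-formylation (MgCl2, Et3N, (CH2O)n, MeCN, reflux) should give the salicylaldehyde F7. Dakin oxidation (H2O2, NaOH, THF/H2O, 0 °C) should pass through the aryl formate F8 to catechol 18. The fallback comes back at 18, which step 12 should convert to 19.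

Step 13. Ruthenium hydride species may move the allyl double bond into conjugation with ring B, or the ring A vinyl group may be drawn into metathesis. Fallback: introduce the C5 prenyl group directly and omit the metathesis. The fallback sets out from 14. PrenylBaCl (from prenyl chloride and activated barium made from BaI2 and lithium biphenylide; THF, −78 °C), an α-selective and 1,2-selective allylic barium reagent, followed by 1 M HCl should give, through the carbinol F9, the dienone (4E)-4-(3-Ar-propylidene)-2,3-bis(3-methylbut-2-en-1-yl)cyclohex-2-en-1-one F10. Hydroxylation as in step 11 should give the ketol F11. TsOH·H2O in toluene should take it through the catechol F12 to 20, where the fallback comes back to the route.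

**Further compounds**

F1 | step 12 | 6-(3-Ar-propyl)-3-methoxy-2-(3-methylbut-2-en-1-yl)cyclohex-2-en-1-one (racemic) | COC1=C(CC=C(C)C)C(=O)C(CCCc2cc(C(C)(C)C=C)c(O[Si](C(C)C)(C(C)C)C(C)C)cc2O[Si](C(C)C)(C(C)C)C(C)C)CC1
F2 | step 12 | 6-(3-Ar-propyl)-3-methoxy-2-(3-methylbut-2-en-1-yl)-1-(prop-2-en-1-yl)cyclohex-2-en-1-ol (diastereomer mixture, not isolated) | COC1=C(CC=C(C)C)C(O)(CC=C)C(CCCc2cc(C(C)(C)C=C)c(O[Si](C(C)C)(C(C)C)C(C)C)cc2O[Si](C(C)C)(C(C)C)C(C)C)CC1
F3 | step 12 | 4-(3-Ar-propyl)-2-(3-methylbut-2-en-1-yl)-3-(prop-2-en-1-yl)cyclohex-2-en-1-one (racemic) | O=C1CCC(CCCc2cc(C(C)(C)C=C)c(O[Si](C(C)C)(C(C)C)C(C)C)cc2O[Si](C(C)C)(C(C)C)C(C)C)C(CC=C)=C1CC=C(C)C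
F4 | step 12 | 6-hydroxy-4-(3-Ar-propyl)-2-(3-methylbut-2-en-1-yl)-3-(prop-2-en-1-yl)cyclohex-2-en-1-one (diastereomer mixture) | O=C1C(O)CC(CCCc2cc(C(C)(C)C=C)c(O[Si](C(C)C)(C(C)C)C(C)C)cc2O[Si](C(C)C)(C(C)C)C(C)C)C(CC=C)=C1CC=C(C)C
F5 | step 12 | 5-(3-Ar-propyl)-3-(3-methylbut-2-en-1-yl)-4-(prop-2-en-1-yl)cyclohex-3-ene-1,2-dione (racemic, not isolated) | O=C1C(=O)CC(CCCc2cc(C(C)(C)C=C)c(O[Si](C(C)C)(C(C)C)C(C)C)cc2O[Si](C(C)C)(C(C)C)C(C)C)C(CC=C)=C1CC=C(C)C
F6 | step 11 | 4-(3-Ar-propyl)-2-(3-methylbut-2-en-1-yl)-3-(prop-2-en-1-yl)phenol | Oc1ccc(CCCc2cc(C(C)(C)C=C)c(O[Si](C(C)C)(C(C)C)C(C)C)cc2O[Si](C(C)C)(C(C)C)C(C)C)c(CC=C)c1CC=C(C)C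
F7 | step 11 | 5-(3-Ar-propyl)-2-hydroxy-3-(3-methylbut-2-en-1-yl)-4-(prop-2-en-1-yl)benzaldehyde | O=Cc1cc(CCCc2cc(C(C)(C)C=C)c(O[Si](C(C)C)(C(C)C)C(C)C)cc2O[Si](C(C)C)(C(C)C)C(C)C)c(CC=C)c(CC=C(C)C)c1O
F8 | step 11 | 5-(3-Ar-propyl)-2-hydroxy-3-(3-methylbut-2-en-1-yl)-4-(prop-2-en-1-yl)phenyl formate (not isolated) | O=COc1cc(CCCc2cc(C(C)(C)C=C)c(O[Si](C(C)C)(C(C)C)C(C)C)cc2O[Si](C(C)C)(C(C)C)C(C)C)c(CC=C)c(CC=C(C)C)c1O
F9 | step 13 | (6E)-6-(3-Ar-propylidene)-3-methoxy-1,2-bis(3-methylbut-2-en-1-yl)cyclohex-2-en-1-ol (racemic, not isolated) | COC1=C(CC=C(C)C)C(O)(CC=C(C)C)/C(=C/CCc2cc(C(C)(C)C=C)c(O[Si](C(C)C)(C(C)C)C(C)C)cc2O[Si](C(C)C)(C(C)C)C(C)C)CC1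
F10 | step 13 | (4E)-4-(3-Ar-propylidene)-2,3-bis(3-methylbut-2-en-1-yl)cyclohex-2-en-1-one | O=C1CC/C(=C\CCc2cc(C(C)(C)C=C)c(O[Si](C(C)C)(C(C)C)C(C)C)cc2O[Si](C(C)C)(C(C)C)C(C)C)C(CC=C(C)C)=C1CC=C(C)C
F11 | step 13 | (4E)-6-hydroxy-4-(3-Ar-propylidene)-2,3-bis(3-methylbut-2-en-1-yl)cyclohex-2-en-1-one (racemic) | O=C1C(O)C/C(=C\CCc2cc(C(C)(C)C=C)c(O[Si](C(C)C)(C(C)C)C(C)C)cc2O[Si](C(C)C)(C(C)C)C(C)C)C(CC=C(C)C)=C1CC=C(C)C
F12 | step 13 | 5-(3-Ar-propyl)-3,4-bis(3-methylbut-2-en-1-yl)benzene-1,2-diol (not isolated) | Oc1c(O)cc(CCCc2cc(C(C)(C)C=C)c(O[Si](C(C)C)(C(C)C)C(C)C)cc2O[Si](C(C)C)(C(C)C)C(C)C)c(CC=C(C)C)c1CC=C(C)C
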